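**Plan**
- Retrosynthesis: the C4 ketone is taken back to a benzylic CH2; rings A and C are then opened together by cutting C8a–C4a, C5–C6 and C6–C7, which leads to a chromium alkoxycarbene whose oxygen (O1) carries a tethered ynol ether; the carbene C–O1 bond, the C4–C4a(sp) bond and the aryl–carbonyl bond are cut last.
- Enabling feature: ring A is a pentasubstituted benzene whose free hydroxyl on C6 lies para to the ring oxygen O1 and between the methoxy groups on C5 and C7. In a carbene benzannulation the C6–OH comes from CO, O1 from the carbene alkoxy group, C5–OMe from the ynol ether and C7–OMe from the methoxyvinyl group.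
- Forward: ring B and the C2–C3–C4 chain are assembled first (acylation, reduction, acetylide alkylation), the alcohol is loaded onto an (E)-3-methoxyacryloyl chromate, and rings C and A then close in one thermal operation; C4 is oxidised last.
- Stereochemistry: the only stereocentre, C2, is set by a catalyst-controlled ketone reduction and is carried through unchanged, because its C–O bond is never broken.

Key step: step 11

Remark: the labels O1, C2–C8a are those of the chroman-4-one core of the target and are also used for the open-chain precursors; the target is (2S).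

**Step 1**
Reactants: 1 1,2-dimethoxybenzene; 2 3-chloropropanoyl chloride
Product: 3 3-chloro-1-(3,4-dimethoxyphenyl)propan-1-one
Conditions: AlCl3, CH2Cl2, 0 °C
Reagents that add atoms: none
Why: Friedel–Crafts acylation of the electron-rich arene takes place para to one methoxy group and so gives the 3,4-dimethoxyphenyl ketone, while the low temperature avoids ether cleavage and loss of HCl.

**Step 2**
Reactants: 3 3-chloro-1-(3,4-dimethoxyphenyl)propan-1-one
Product: 4 (1S)-3-chloro-1-(3,4-dimethoxyphenyl)propan-1-ol
Conditions: (R)-2-methyl-CBS-oxazaborolidine (10 mol %), BH3·SMe2, THF, 0 °C; MeOH quench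
Reagents that add atoms: none
Why: Corey–Bakshi–Shibata reduction of an aryl 2-chloroethyl ketone, in which the (R)-catalyst binds the ketone with the aryl group as the large substituent and delivers hydride to the Re face, should set the carbinol carbon (the later C2) as (S).

**Step 3**
Reactants: 4 (1S)-3-chloro-1-(3,4-dimethoxyphenyl)propan-1-ol
Product: 5 tert-butyl{[(1S)-3-chloro-1-(3,4-dimethoxyphenyl)propyl]oxy}dimethylsilane
Conditions: TBSCl, imidazole, DMF, rt
Reagents that add atoms: tert-butyldimethylsilyl chloride, CC(C)(C)[Si](C)(C)Cl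
Why: Standard imidazole-promoted silylation masks the alcohol so that the later strongly basic alkylation cannot close an oxetane.

**Step 4**
Reactants: 5 tert-butyl{[(1S)-3-chloro-1-(3,4-dimethoxyphenyl)propyl]oxy}dimethylsilane
Product: 6 tert-butyl{[(1S)-1-(3,4-dimethoxyphenyl)-3-iodopropyl]oxy}dimethylsilane
Conditions: NaI, acetone, reflux
Reagents that add atoms: sodium iodide, [Na+].[I-]
Why: Finkelstein exchange at the primary carbon, driven by precipitation of NaCl, provides the iodide needed for acetylide alkylation.

**Step 5**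
Reactants: 6 tert-butyl{[(1S)-1-(3,4-dimethoxyphenyl)-3-iodopropyl]oxy}dimethylsilane; 7 2-chloro-1,1-dimethoxyethane (chloroacetaldehyde dimethyl acetal)
Product: 9 tert-butyl{[(1S)-1-(3,4-dimethoxyphenyl)-5-methoxypent-4-yn-1-yl]oxy}dimethylsilane, via lithium methoxyacetylide 8 (not isolated)
Conditions: 7, LiNEt2 (from Et2NH and n-BuLi, 3 equiv per 7), THF, −10 → 0 °C; then 6, HMPA, 0 °C → rt
Reagents that add atoms: none
Why: Two eliminations and a deprotonation convert the chloroacetal into lithium methoxyacetylide, which is alkylated by the primary iodide in an SN2 reaction promoted by HMPA, and the basic medium preserves the acid-labile ynol ether.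

**Step 6**
Reactants: 9 tert-butyl{[(1S)-1-(3,4-dimethoxyphenyl)-5-methoxypent-4-yn-1-yl]oxy}dimethylsilane
Product: 10 (1S)-1-(3,4-dimethoxyphenyl)-5-methoxypent-4-yn-1-ol
Conditions: Bu4NF, THF, 0 °C → rt
Reagents that add atoms: none
Why: Fluoride-induced desilylation under non-acidic conditions frees the alcohol without touching the ynol ether or the carbinol C–O bond.

**Step 7**
Reactants: 11 methyl (2E)-3-methoxyprop-2-enoate
Product: 12 sodium (2E)-3-methoxyprop-2-enoate
Conditions: NaOH (1.0 equiv), MeOH/H2O, rt; evaporate and dry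
Reagents that add atoms: sodium hydroxide, [Na+].[OH-]
Why: Saponification at the acyl carbon of this vinylogous carbonate should give the dry carboxylate salt with the E geometry intact, and isolation as the salt avoids acid-induced enol ether hydrolysis.

**Step 8**
Reactants: 12 sodium (2E)-3-methoxyprop-2-enoate
Product: 13 (2E)-3-methoxyprop-2-enoyl chloride
Conditions: (COCl)2, DMF (cat.), CH2Cl2, 0 °C → rt
Reagents that add atoms: oxalyl chloride, O=C(Cl)C(Cl)=O
Why: Vilsmeier-type activation of the carboxylate by oxalyl chloride gives the acid chloride without disturbing the E double bond.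

**Step 9**
Reactants: 14 hexacarbonylchromium, Cr(CO)6; 13 (2E)-3-methoxyprop-2-enoyl chloride
Product: 17 tetramethylammonium pentacarbonyl[(2E)-3-methoxyprop-2-enoyl]chromate, via disodium pentacarbonylchromate 15 (not isolated), via sodium acylchromate 16 (not isolated)
Conditions: NaC10H8 (2.1 equiv, THF solution), THF, −78 °C; then 13, −78 → 0 °C; then Me4NBr, H2O, 0 °C
Reagents that add atoms: tetramethylammonium bromide, C[N+](C)(C)C.[Br-]
Why: Two-electron reduction of Cr(CO)6 gives the strongly nucleophilic dianion Na2Cr(CO)5, which undergoes acyl substitution with the acid chloride to give the acylchromate, and this entry is chosen because it carries the E geometry of the acid chloride, whereas (E)-2-methoxyvinyllithium would be prone to β-elimination.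

**Step 10**
Reactants: 17 tetramethylammonium pentacarbonyl[(2E)-3-methoxyprop-2-enoyl]chromate; 10 (1S)-1-(3,4-dimethoxyphenyl)-5-methoxypent-4-yn-1-ol
Product: 19 pentacarbonyl[(2E)-1-{[(1S)-1-(3,4-dimethoxyphenyl)-5-methoxypent-4-yn-1-yl]oxy}-3-methoxyprop-2-en-1-ylidene]chromium, via acetoxycarbene complex 18 (not isolated)
Conditions: AcBr, CH2Cl2, −40 °C; then 10, 2,6-di-tert-butyl-4-methylpyridine, −40 → 0 °C; cold NaHCO3 wash, rapid chromatography
Reagents that add atoms: none
Why: O-acetylation of the acylate gives an anhydride-like acyloxycarbene whose carbene carbon undergoes addition–elimination with the secondary alcohol (acyloxy/alkoxy exchange), so the carbinol C–O bond and its (S) configuration are untouched, and the hindered pyridine buffers the acetic acid that would otherwise add to the ynol ether.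

**Step 11**
Reactants: 19 pentacarbonyl[(2E)-1-{[(1S)-1-(3,4-dimethoxyphenyl)-5-methoxypent-4-yn-1-yl]oxy}-3-methoxyprop-2-en-1-ylidene]chromium
Product: 22 (2S)-2-(3,4-dimethoxyphenyl)-5,7-dimethoxychroman-6-ol, via tricarbonylchromium dienylketene complex 20 (not isolated), via tricarbonylchromium arene complex 21 (not isolated)
Conditions: THF (0.01 M), 55 °C, argon; then air, daylight, Et2O, rt
Reagents that add atoms: none
Why: Proposed new method: on warming, the ynol ether should insert into the Cr=C8a bond, either after loss of one CO from zerovalent chromium or by polar attack of its nucleophilic carbon C4a on the electrophilic carbene carbon as ynamines do, forming C8a–C4a and a methoxy-stabilised dienylcarbene at C5; CO insertion there (C5–C6) gives the chromium-bound dienylketene 20, whose electrocyclisation onto C7 (C6–C7) and tautomerisation give the phenol as its Cr(CO)3 complex 21, which air oxidation releases. The closest known reactions are the intramolecular Dötz benzannulation of alkenyl- and aryl(alkoxy)carbene chromium complexes that carry an alkyne on the carbene oxygen, the insertion of ynamines into Fischer carbene complexes, and the thermal or photochemical benzannulation of dienyl(alkoxy)carbene chromium complexes to ortho-alkoxyphenols; an ynol ether combined with a β-methoxyvinyl carbene has not been shown. Ring C closes by a 6-exo-dig-type insertion of the tethered alkyne, and ring A by disrotatory 6π electrocyclisation of the dienylketene. No stereocentre is formed, and C2 is a spectator whose C–O bond is never broken, so the (S) configuration from step 2 persists. The step needs C4a, not C5, to bond to C8a, and CO insertion in place of cyclopentannulation: the three-carbon oxygen tether and the polarisation of the ynol ether both direct C4a to the carbene carbon, the ring C double bond holds C5 and C8 cis, and a chromium alkoxycarbene in THF favours the ketene path. High dilution suppresses intermolecular insertion.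

**Step 12**
Reactants: 22 (2S)-2-(3,4-dimethoxyphenyl)-5,7-dimethoxychroman-6-ol
Product: 23 (2S)-2-(3,4-dimethoxyphenyl)-5,7-dimethoxychroman-6-yl acetate
Conditions: Ac2O, pyridine, DMAP (cat.), CH2Cl2, rt
Reagents that add atoms: acetic anhydride, CC(=O)OC(C)=O
Why: DMAP-catalysed acetylation of the hindered phenol protects the hydroquinone monoether from quinone formation in the oxidation that follows.

**Step 13**
Reactants: 23 (2S)-2-(3,4-dimethoxyphenyl)-5,7-dimethoxychroman-6-yl acetate
Product: 25 (2S)-2-(3,4-dimethoxyphenyl)-5,7-dimethoxy-4-oxochroman-6-yl acetate, via flavan-4-ol acetate 24 (not isolated)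
Conditions: DDQ (2.5 equiv), 1,4-dioxane/H2O (9:1), rt
Reagents that add atoms: water, O
Why: DDQ benzylic oxidation by hydride abstraction at C4 gives a cation stabilised by O1 and the C5 and C7 methoxy groups, water traps it and a second hydride abstraction from the carbinol gives the ketone, while C2–H should be less reactive because the O1 lone pair is engaged with ring A.

**Step 14**
Reactants: 25 (2S)-2-(3,4-dimethoxyphenyl)-5,7-dimethoxy-4-oxochroman-6-yl acetate
Product: 26 (2S)-2-(3,4-dimethoxyphenyl)-6-hydroxy-5,7-dimethoxychroman-4-one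
Conditions: HCl in MeOH, 0 °C → rt
Reagents that add atoms: none
Why: Acid-catalysed transesterification removes the aryl acetate, and acid is chosen because flavanones open to chalcones and racemise at C2 under basic conditions but are configurationally stable in acid.

**Compound list**
1 | 1,2-dimethoxybenzene | COc1ccccc1OC | starting material
2 | 3-chloropropanoyl chloride | ClCCC(Cl)=O | starting material
3 | 3-chloro-1-(3,4-dimethoxyphenyl)propan-1-one | O=C(CCCl)c1ccc(OC)c(OC)c1 | intermediate
4 | (1S)-3-chloro-1-(3,4-dimethoxyphenyl)propan-1-ol | ClCC[C@H](O)c1ccc(OC)c(OC)c1 | intermediate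
5 | tert-butyl{[(1S)-3-chloro-1-(3,4-dimethoxyphenyl)propyl]oxy}dimethylsilane | ClCC[C@H](O[Si](C)(C)C(C)(C)C)c1ccc(OC)c(OC)c1 | intermediate
6 | tert-butyl{[(1S)-1-(3,4-dimethoxyphenyl)-3-iodopropyl]oxy}dimethylsilane | ICC[C@H](O[Si](C)(C)C(C)(C)C)c1ccc(OC)c(OC)c1 | intermediate
7 | 2-chloro-1,1-dimethoxyethane (chloroacetaldehyde dimethyl acetal) | COC(CCl)OC | starting material
8 | lithium methoxyacetylide | [Li]C#COC | intermediate
9 | tert-butyl{[(1S)-1-(3,4-dimethoxyphenyl)-5-methoxypent-4-yn-1-yl]oxy}dimethylsilane | COC#CCC[C@H](O[Si](C)(C)C(C)(C)C)c1ccc(OC)c(OC)c1 | intermediate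
10 | (1S)-1-(3,4-dimethoxyphenyl)-5-methoxypent-4-yn-1-ol | COC#CCC[C@H](O)c1ccc(OC)c(OC)c1 | intermediate
11 | methyl (2E)-3-methoxyprop-2-enoate | CO/C=C/C(=O)OC | starting material
12 | sodium (2E)-3-methoxyprop-2-enoate | CO/C=C/C(=O)[O-].[Na+] | intermediate
13 | (2E)-3-methoxyprop-2-enoyl chloride | CO/C=C/C(Cl)=O | intermediate
14 | hexacarbonylchromium, Cr(CO)6 | O=C=[Cr](=C=O)(=C=O)(=C=O)(=C=O)=C=O | starting material
15 | disodium pentacarbonylchromate, Na2Cr(CO)5 | [Na+].[Na+].O=C=[Cr-2](=C=O)(=C=O)(=C=O)=C=O | intermediate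
16 | sodium pentacarbonyl[(2E)-3-methoxyprop-2-enoyl]chromate | [Na+].CO/C=C/C(=O)[Cr-](=C=O)(=C=O)(=C=O)(=C=O)=C=O | intermediate
17 | tetramethylammonium pentacarbonyl[(2E)-3-methoxyprop-2-enoyl]chromate | C[N+](C)(C)C.CO/C=C/C(=O)[Cr-](=C=O)(=C=O)(=C=O)(=C=O)=C=O | intermediate
18 | [(2E)-1-acetoxy-3-methoxyprop-2-en-1-ylidene]pentacarbonylchromium | CO/C=C/C(OC(C)=O)=[Cr](=C=O)(=C=O)(=C=O)(=C=O)=C=O | intermediate
19 | pentacarbonyl[(2E)-1-{[(1S)-1-(3,4-dimethoxyphenyl)-5-methoxypent-4-yn-1-yl]oxy}-3-methoxyprop-2-en-1-ylidene]chromium | COC#CCC[C@H](OC(/C=C/OC)=[Cr](=C=O)(=C=O)(=C=O)(=C=O)=C=O)c1ccc(OC)c(OC)c1 | intermediate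
20 | Cr(CO)3 complex of 2-[(2S)-2-(3,4-dimethoxyphenyl)-6-[(E)-2-methoxyethenyl]-3,4-dihydro-2H-pyran-5-yl]-2-methoxyethen-1-one (metal π-bound to the vinylketene, written as a separate component) | COc1ccc([C@@H]2CCC(C(OC)=C=O)=C(/C=C/OC)O2)cc1OC.O=C=[Cr](=C=O)=C=O | intermediate
21 | tricarbonyl[η6-(2S)-2-(3,4-dimethoxyphenyl)-5,7-dimethoxychroman-6-ol]chromium (metal on ring A, written as a separate component) | COc1ccc([C@@H]2CCc3c(cc(OC)c(O)c3OC)O2)cc1OC.O=C=[Cr](=C=O)=C=O | intermediate
22 | (2S)-2-(3,4-dimethoxyphenyl)-5,7-dimethoxychroman-6-ol | COc1ccc([C@@H]2CCc3c(cc(OC)c(O)c3OC)O2)cc1OC | intermediate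
23 | (2S)-2-(3,4-dimethoxyphenyl)-5,7-dimethoxychroman-6-yl acetate | COc1ccc([C@@H]2CCc3c(cc(OC)c(OC(C)=O)c3OC)O2)cc1OC | intermediate
24 | (2S)-2-(3,4-dimethoxyphenyl)-4-hydroxy-5,7-dimethoxychroman-6-yl acetate (both C4 epimers) | COc1ccc([C@@H]2CC(O)c3c(cc(OC)c(OC(C)=O)c3OC)O2)cc1OC | intermediate
25 | (2S)-2-(3,4-dimethoxyphenyl)-5,7-dimethoxy-4-oxochroman-6-yl acetate | COc1ccc([C@@H]2CC(=O)c3c(cc(OC)c(OC(C)=O)c3OC)O2)cc1OC | intermediate
26 | (2S)-2-(3,4-dimethoxyphenyl)-6-hydroxy-5,7-dimethoxychroman-4-one | COc1ccc([C@@H]2CC(=O)c3c(cc(OC)c(O)c3OC)O2)cc1OC | target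

**Step count**
Total: 14 steps. Longest linear sequence: 11 steps (steps 1–6, then 10–14); the chromium branch (steps 7–9) joins at step 10.

**Steps most likely to fail**

1. Step 11. The cascade may stall after alkyne insertion because the methoxy-stabilised carbene at C5 is slow to take up CO, it may divert to cyclopentannulation without CO, or the ynol ether may be consumed by adventitious acid before it inserts. The fallback builds the same chromanol by known chemistry and sets out from ketone 3. Et3N in CH2Cl2 eliminates HCl to give 1-(3,4-dimethoxyphenyl)prop-2-en-1-one F1. Acid-catalysed Friedel–Crafts conjugate addition (BF3·OEt2, dioxane, under argon) of commercial 2,6-dimethoxybenzene-1,4-diol at its only free ring position gives 3-(2,5-dihydroxy-4,6-dimethoxyphenyl)-1-(3,4-dimethoxyphenyl)propan-1-one F2, which already carries ring A with the correct substituent pattern. Noyori transfer hydrogenation with RuCl[(R,R)-TsDPEN](p-cymene) and HCO2H/Et3N should give (1R)-3-(2,5-dihydroxy-4,6-dimethoxyphenyl)-1-(3,4-dimethoxyphenyl)propan-1-ol F3. Intramolecular Mitsunobu etherification (PPh3, DIAD, THF, 0 °C; betaine pre-formed) by the unhindered phenol then closes ring C with inversion, and the sequence comes back to the route at chromanol 22.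

2. Step 9. The dianion may transfer an electron to, or add in conjugate fashion to, the vinylogous acid chloride instead of substituting at the acyl carbon, and the acylate may be acylated a second time. The fallback uses the classical organolithium entry to Fischer carbene complexes and sets out from Cr(CO)6 14. Methoxyethene is brominated (Br2, CH2Cl2, −78 °C) to 1,2-dibromo-1-methoxyethane F4 and dehydrobrominated (N,N-diethylaniline, 90 °C) to (Z)-1-bromo-2-methoxyethene F5. Bromine–lithium exchange (t-BuLi, Et2O, −78 °C) gives the chelation-stabilised (Z)-2-methoxyvinyllithium F6, which adds to 14 to give lithium pentacarbonyl[(2Z)-3-methoxyprop-2-enoyl]chromate F7, exchanged with Me4NBr to tetramethylammonium pentacarbonyl[(2Z)-3-methoxyprop-2-enoyl]chromate F8. Activation and alcoholysis as in step 10, through [(2Z)-1-acetoxy-3-methoxyprop-2-en-1-ylidene]pentacarbonylchromium F9 and alcohol 10, give pentacarbonyl[(2Z)-1-{[(1S)-1-(3,4-dimethoxyphenyl)-5-methoxypent-4-yn-1-yl]oxy}-3-methoxyprop-2-en-1-ylidene]chromium F10. Thermolysis as in step 11 passes through the Cr(CO)3 complex of 2-[(2S)-2-(3,4-dimethoxyphenyl)-6-[(Z)-2-methoxyethenyl]-3,4-dihydro-2H-pyran-5-yl]-2-methoxyethen-1-one F11 and arene complex 21. Because C7 ends as an sp2 ring carbon, the Z geometry should converge on the same arene, and the sequence comes back to the route at chromanol 22.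

3. Step 13. Hydride abstraction may occur at C2 instead of C4, or the C4 cation may lose a C3 proton and be oxidised further to the flavene, flavylium or flavone level. The fallback sets out from acetate 23 and separates hydroxylation from alcohol oxidation: one equivalent of DDQ in CH2Cl2/pH 7 buffer at 0 °C is used so that the cation is only trapped by water, flavan-4-ol acetate 24 is isolated, and it is then oxidised with MnO2 in CH2Cl2, a surface oxidant selective for benzylic alcohols that cannot dehydrogenate the product or attack C2; this comes back to the route at ketone 25 and makes no compound outside the list (F0).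

**Further compounds**
F1 | step 11 | 1-(3,4-dimethoxyphenyl)prop-2-en-1-one | C=CC(=O)c1ccc(OC)c(OC)c1
F2 | step 11 | 3-(2,5-dihydroxy-4,6-dimethoxyphenyl)-1-(3,4-dimethoxyphenyl)propan-1-one | COc1ccc(C(=O)CCc2c(O)cc(OC)c(O)c2OC)cc1OC
F3 | step 11 | (1R)-3-(2,5-dihydroxy-4,6-dimethoxyphenyl)-1-(3,4-dimethoxyphenyl)propan-1-ol | COc1ccc([C@H](O)CCc2c(O)cc(OC)c(O)c2OC)cc1OC
F4 | step 9 | 1,2-dibromo-1-methoxyethane | COC(Br)CBr
F5 | step 9 | (Z)-1-bromo-2-methoxyethene | CO/C=C\Br
F6 | step 9 | (Z)-2-methoxyvinyllithium | CO/C=C\[Li]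
F7 | step 9 | lithium pentacarbonyl[(2Z)-3-methoxyprop-2-enoyl]chromate | [Li+].CO/C=C\C(=O)[Cr-](=C=O)(=C=O)(=C=O)(=C=O)=C=O
F8 | step 9 | tetramethylammonium pentacarbonyl[(2Z)-3-methoxyprop-2-enoyl]chromate | C[N+](C)(C)C.CO/C=C\C(=O)[Cr-](=C=O)(=C=O)(=C=O)(=C=O)=C=O
F9 | step 9 | [(2Z)-1-acetoxy-3-methoxyprop-2-en-1-ylidene]pentacarbonylchromium | CO/C=C\C(OC(C)=O)=[Cr](=C=O)(=C=O)(=C=O)(=C=O)=C=O
F10 | step 9 | pentacarbonyl[(2Z)-1-{[(1S)-1-(3,4-dimethoxyphenyl)-5-methoxypent-4-yn-1-yl]oxy}-3-methoxyprop-2-en-1-ylidene]chromium | COC#CCC[C@H](OC(/C=C\OC)=[Cr](=C=O)(=C=O)(=C=O)(=C=O)=C=O)c1ccc(OC)c(OC)c1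
F11 | step 9 | Cr(CO)3 complex of 2-[(2S)-2-(3,4-dimethoxyphenyl)-6-[(Z)-2-methoxyethenyl]-3,4-dihydro-2H-pyran-5-yl]-2-methoxyethen-1-one | COc1ccc([C@@H]2CCC(C(OC)=C=O)=C(/C=C\OC)O2)cc1OC.O=C=[Cr](=C=O)=C=O
F0 | step 13 | none | none
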